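**Plan**

1. Retrosynthesis (eremophilane numbering): the C3 ester is cut first; the C8/C9 diol and the C10 hydrogen go back to a C9=C10 alkene; ring A is then cut at C1–C2 and C4–C5, leaving ring B and a three-carbon unit C2–C3(=O)–C4(CH3).
2. Enabling feature: in ring B, C10 is flanked by C1, C5 and C9, so ring B can be written as the 2-methylene-1,3-diol C5(OH)–C10(=C1H2)–C9(OH), and C2–C3(=O)–C4 is a 3-oxoglutarate less two CO2.
3. A 2-methyl-3-oxoglutarate tethered across O5 and O9 (temporary ten-membered dilactone) undergoes two decarboxylative Claisen (Carroll) shifts: first O5 to C1 (bond C1–C2), then O9 to C5 (bond C4–C5). Both tether carbonyls leave as CO2.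
4. Forward: (S)-carvone to the diol (three steps), tether, cascade (ring A onto ring B), then C8 ketone, trans ring fusion, C9 and C8 hydroxyls, acetonide, side chain as a diynoate, semihydrogenation, deprotection.
5. Stereochemistry: C7 from (S)-carvone; C9–O of the diol by hydroxyl-directed epoxidation; C5 by suprafacial [3,3] transfer from C9–O; C4 by axial protonation anti to C14; C10 and C3 in one dissolving-metal reduction; C9 by Rubottom oxidation and C8 by L-Selectride, the former governed by the axial C14 methyl; side-chain carbinol from (S)-pent-1-yn-3-ol; both Z alkenes by Lindlar hydrogenation.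

Key step: step 8

Remark: eremophilane numbering is used throughout, also for ring B precursors (decalin C1–C10, ring fusion at C5 and C10, C14 on C5, C15 on C4, isopropenyl C11–C13 on C7; ring A = C1–C5 and C10, ring B = C5–C10). β is the face of C14, α the opposite face.

**Route**

Step 1
Reactants: 1 2,2,6-trimethyl-4H-1,3-dioxin-4-one
Product: 2 6-ethyl-2,2-dimethyl-4H-1,3-dioxin-4-one
Conditions: LDA, THF, DMPU, −78 °C; MeI, −78 to 0 °C
Reagents that add atoms: iodomethane, CI
Why: Deprotonation of the 6-methyl group gives the extended dienolate of the vinylogous ester, which should be alkylated at the exocyclic γ-carbon (vinylogous enolate alkylation); no stereocenter is formed.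

Step 2
Reactants: 2 6-ethyl-2,2-dimethyl-4H-1,3-dioxin-4-one
Product: 3 allyl 2-(2,2-dimethyl-4-oxo-4H-1,3-dioxin-6-yl)propanoate (racemic)
Conditions: LiHMDS (2.1 equiv), THF, −78 °C; allyl chloroformate; aq NH4Cl
Reagents that add atoms: allyl chloroformate, C=CCOC(=O)Cl
Why: A second γ-deprotonation and C-acylation of the dienolate by the chloroformate (γ-acylation of a dioxinone dienolate) installs the carboxyl carbon; the new center is racemic and is erased in step 8.

Step 3
Reactants: 3 allyl 2-(2,2-dimethyl-4-oxo-4H-1,3-dioxin-6-yl)propanoate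
Product: 4 2-(2,2-dimethyl-4-oxo-4H-1,3-dioxin-6-yl)propanoic acid (racemic, used at once)
Conditions: Pd(PPh3)4 (cat.), morpholine, THF, 0 °C; cold dilute HCl
Reagents that add atoms: none
Why: Pd-catalyzed allyl transfer to morpholine (Tsuji–Trost deallylation) should free the acid under neutral conditions that leave the dioxinone intact.

Step 4
Reactants: 5 (S)-(+)-carvone
Product: 6 (1S,5S)-1,2-dimethyl-5-(prop-1-en-2-yl)cyclohex-2-en-1-ol (OH cis to isopropenyl)
Conditions: MeLi, Et2O, −78 °C; H2O
Reagents that add atoms: methyllithium, [Li]C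
Why: 1,2-Addition of MeLi to the enone carbonyl (future C5) by axial attack anti to the equatorial isopropenyl group should place the hydroxyl cis to isopropenyl; this center only steers step 5 and is erased in step 8.

Step 5
Reactants: 6 (1S,5S)-1,2-dimethyl-5-(prop-1-en-2-yl)cyclohex-2-en-1-ol
Product: 7 2,3-epoxide of 6 with the oxirane oxygen cis to the hydroxyl and to isopropenyl
Conditions: VO(acac)2 (cat.), t-BuOOH, CH2Cl2, 0 °C to rt
Reagents that add atoms: tert-butyl hydroperoxide, CC(C)(C)OO
Why: Hydroxyl-directed vanadium-catalyzed epoxidation delivers oxygen syn to the tertiary hydroxyl and only to the allylic ring alkene, which sets the C9–O bond on the α face and leaves the isopropenyl group untouched.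

Step 6
Reactants: 7 2,3-epoxide of 6
Product: 8 (1S,3R,5S)-1-methyl-2-methylidene-5-(prop-1-en-2-yl)cyclohexane-1,3-diol (both OH cis to isopropenyl)
Conditions: LiNEt2 (from Et2NH and n-BuLi, 4 equiv), Et2O, 0 °C to reflux; H2O
Reagents that add atoms: none
Why: Base-promoted isomerization of the epoxide to the allylic alcohol (syn β-elimination by the lithium amide) should remove a proton from the methyl group on the quaternary oxirane carbon and give the exocyclic C10=C1 alkene, with the C9–O configuration retained.

Step 7
Reactants: 8 (1S,3R,5S)-1-methyl-2-methylidene-5-(prop-1-en-2-yl)cyclohexane-1,3-diol; 4 2-(2,2-dimethyl-4-oxo-4H-1,3-dioxin-6-yl)propanoic acid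
Product: 9 ester of 8 at the secondary hydroxyl (O9) with acid 4 (epimers at the propanoate α-carbon)
Conditions: DCC, DMAP (cat.), CH2Cl2, 0 °C
Reagents that add atoms: none
Why: Steglich esterification should acylate the secondary allylic hydroxyl and leave the hindered tertiary one free; no ring stereocenter is touched.

Step 8
Reactants: 9 ester of 8 at O9 with acid 4
Product: 15 eremophila-9,11-dien-3-one (4β-CH3; 5β-CH3; 7α-isopropenyl), via acylketene 10 (not isolated), via dilactone 11 (not isolated), via lactone acid 12 (not isolated), via keto lactone 13 (not isolated), via keto acid 14 (not isolated)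
Conditions: xylenes, 140 °C, high dilution (slow addition of 9)
Reagents that add atoms: none
Why: Proposed new method: at 140 °C the dioxinone of 9 loses acetone by retro-[4+2] to acylketene 10, which the tertiary C5 hydroxyl traps to the ten-membered bis(β-keto ester) 11 (acylketene macrolactonization); the tertiary allylic ester then undergoes a Carroll (decarboxylative Claisen, [3,3]) shift through its enol that joins C2 to the exocyclic C1 and moves the alkene to C10=C5 (12, then 13 after loss of CO2), and the remaining secondary allylic β-keto lactone repeats the [3,3] shift from O9 to C5, joining C4 to C5 (14), and decarboxylates to 15. The closest known reactions are the Carroll rearrangement of tertiary allylic acetoacetates and the Ireland–Claisen ring contraction of macrolactones; a doubly tethered 3-oxoglutarate serving as a three-carbon unit in two successive Carroll shifts is new. The temporary macrolactone closes by O-acylation, and ring A closes in the second shift as a six-membered ring in a 6-endo sense, through a bicyclo[3.3.1]-like transition state in which the lactone enol carbon C4 reaches the far end of the C10=C5 bond. C5 is set by suprafacial transfer from the α C9–O bond (cis to isopropenyl), so C4 enters on the α face and C14 stays β, the face opposite to the one a conjugate addition to a 5-substituted cyclohexenone would choose; C4 is set when the enol left by the last decarboxylation ketonizes, by axial protonation anti to C14, which also gives the equatorial methyl. The step needs the tertiary ester to rearrange before the secondary one (the reverse order would join C4 to C1 and close the ring at C9); the more substituted carbinol carbon, the unsubstituted enol terminus C2 and the birth of this ester in its enol form from the ketene should secure that order, and high dilution suppresses intermolecular ketene capture.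

Step 9
Reactants: 15 eremophila-9,11-dien-3-one
Product: 16 eremophila-9,11-diene-3,8-dione (4β-CH3; 5β-CH3; 7α-isopropenyl)
Conditions: Rh2(cap)4 (dirhodium tetracaprolactamate, Rh2(C6H10NO)4, 1 mol %), 70% aq t-BuOOH, 1,2-dichloroethane, 40 °C
Reagents that add atoms: tert-butyl hydroperoxide, CC(C)(C)OO
Why: Radical allylic oxidation should take place at C8, the methylene next to the CH end of the trisubstituted alkene (the regiochemistry of Δ5-steroid to 7-ketone oxidations), because abstraction there gives the allyl radical with a tertiary terminus; no stereocenter is formed and the equatorial C7 substituent is kept.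

Step 10
Reactants: 16 eremophila-9,11-diene-3,8-dione
Product: 18 3α,8-bis(trimethylsilyloxy)eremophila-8,11-diene (10α-H), via dilithium enolate 17 (not isolated)
Conditions: Li, NH3(l), THF, t-BuOH (2.5 equiv), −78 °C; isoprene; evaporate NH3; TMSCl, Et3N, THF, −78 to 0 °C
Reagents that add atoms: chlorotrimethylsilane, C[Si](C)(C)Cl
Why: Dissolving-metal (Birch-type) reduction: the enone is reduced and protonated at C10 on the axial α face anti to C14, which gives the trans ring fusion and the C8–C9 lithium enolate, while the saturated C3 ketone is reduced to the more stable equatorial 3α-alkoxide; silylation fixes the regiodefined enol ether and masks O3.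

Step 11
Reactants: 18 3α,8-bis(trimethylsilyloxy)eremophila-8,11-diene
Product: 21 3α,9α-dihydroxyeremophil-11-en-8-one (10α-H), via silyloxy epoxide 19 (not isolated), via silyloxy ketone 20 (not isolated)
Conditions: mCPBA (1.05 equiv), CH2Cl2, −20 °C; then citric acid, MeOH, rt
Reagents that add atoms: 3-chloroperbenzoic acid, OOC(=O)c1cccc(Cl)c1
Why: Rubottom oxidation: the peracid should epoxidize the electron-rich silyl enol ether far faster than the isopropenyl alkene and from the α face, since the β face at C9 is shielded by the syn-axial C14 methyl; silyl migration gives the α-silyloxy ketone and acidic methanolysis frees both hydroxyls, so the C9 hydroxyl is α (equatorial).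

Step 12
Reactants: 21 3α,9α-dihydroxyeremophil-11-en-8-one
Product: 22 eremophil-11-ene-3α,8α,9α-triol (10α-H)
Conditions: LiBH(s-Bu)3 (L-Selectride, 3.5 equiv), THF, −78 °C; aq NH4Cl
Reagents that add atoms: none
Why: Bulky trialkylborohydride reduction: hydride should attack the C8 carbonyl along the equatorial trajectory from the β face, giving the axial 8α-alcohol cis to the 9α-hydroxyl and to the equatorial isopropenyl group.

Step 13
Reactants: 22 eremophil-11-ene-3α,8α,9α-triol
Product: 23 8,9-O-isopropylidene derivative of 22 (3α-OH free)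
Conditions: 2,2-dimethoxypropane, PPTS (cat.), acetone, rt
Reagents that add atoms: 2,2-dimethoxypropane, COC(C)(C)OC
Why: Acetonide formation is selective for the cis-vicinal 8,9-diol (five-membered dioxolane) and leaves the isolated 3-hydroxyl free; no stereocenter changes.

Step 14
Reactants: 24 (S)-pent-1-yn-3-ol
Product: 25 (S)-4-hydroxyhex-2-ynoic acid
Conditions: n-BuLi (2.1 equiv), THF, −78 to 0 °C; CO2; dilute HCl
Reagents that add atoms: carbon dioxide, O=C=O
Why: Double deprotonation gives the alkoxide acetylide, whose carbon end is carboxylated by CO2 (acetylide carboxylation); the carbinol center is not involved.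

Step 15
Reactants: 26 hex-2-ynoic acid; 25 (S)-4-hydroxyhex-2-ynoic acid
Product: 28 (S)-4-(hex-2-ynoyloxy)hex-2-ynoic acid, via hex-2-ynoyl chloride 27 (not isolated)
Conditions: 26, (COCl)2, DMF (cat.), CH2Cl2, 0 °C to rt; then 25, CH2Cl2, 0 °C to rt (no base)
Reagents that add atoms: none
Why: O-Acylation of a hydroxy acid by an acid chloride without base (as in the preparation of O-acyl α-hydroxy acids) esterifies the secondary hydroxyl while the carboxylic acid stays free; the C–O bond at the stereocenter is not broken.

Step 16
Reactants: 23 8,9-O-isopropylidene derivative of 22; 28 (S)-4-(hex-2-ynoyloxy)hex-2-ynoic acid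
Product: 29 3α-O-[(S)-4-(hex-2-ynoyloxy)hex-2-ynoyl] derivative of 23
Conditions: DCC, DMAP (cat.), CH2Cl2, −20 to 0 °C
Reagents that add atoms: none
Why: Steglich esterification of the equatorial 3α-hydroxyl; carrying the side chain as alkynes avoids the Z to E isomerization that (Z)-enoic acids can suffer under acyl-transfer catalysis, and no stereocenter is touched.

Step 17
Reactants: 29 3α-O-[(S)-4-(hex-2-ynoyloxy)hex-2-ynoyl] derivative of 23
Product: 30 3α-O-[(S,Z)-4-((Z)-hex-2-enoyloxy)hex-2-enoyl] derivative of 23
Conditions: H2 (1 atm), Pd/CaCO3 poisoned with Pb(OAc)2 (Lindlar catalyst), quinoline, EtOAc, rt, stopped after uptake of 2 equiv H2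
Reagents that add atoms: none
Why: Lindlar semihydrogenation adds H2 syn to both ynoates and should give both (Z)-enoates, while the poisoned catalyst leaves the 1,1-disubstituted isopropenyl alkene alone.

Step 18
Reactants: 30 3α-O-[(S,Z)-4-((Z)-hex-2-enoyloxy)hex-2-enoyl] derivative of 23
Product: 31 target compound CNP0271544.1
Conditions: AcOH/H2O (4:1), 45 °C
Reagents that add atoms: none
Why: Mild acid hydrolysis of the cis-fused acetonide should free the 8α,9α-diol without touching the enoate esters, the acylated allylic center or the isopropenyl group.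

**Compound list**

1 | 2,2,6-trimethyl-4H-1,3-dioxin-4-one | CC1=CC(=O)OC(C)(C)O1 | starting material
2 | 6-ethyl-2,2-dimethyl-4H-1,3-dioxin-4-one | CCC1=CC(=O)OC(C)(C)O1 | intermediate
3 | allyl 2-(2,2-dimethyl-4-oxo-4H-1,3-dioxin-6-yl)propanoate (racemic) | C=CCOC(=O)C(C)C1=CC(=O)OC(C)(C)O1 | intermediate
4 | 2-(2,2-dimethyl-4-oxo-4H-1,3-dioxin-6-yl)propanoic acid (racemic) | OC(=O)C(C)C1=CC(=O)OC(C)(C)O1 | intermediate
5 | (S)-(+)-carvone | C=C(C)[C@@H]1CC(=O)C(C)=CC1 | starting material
6 | (1S,5S)-1,2-dimethyl-5-(prop-1-en-2-yl)cyclohex-2-en-1-ol, OH cis to isopropenyl | C=C(C)[C@@H]1C[C@](C)(O)C(C)=CC1 | intermediate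
7 | 2,3-epoxide of 6, oxirane oxygen cis to OH and isopropenyl | C=C(C)[C@@H]1C[C@](C)(O)[C@]2(C)O[C@@H]2C1 | intermediate
8 | (1S,3R,5S)-1-methyl-2-methylidene-5-(prop-1-en-2-yl)cyclohexane-1,3-diol | C=C(C)[C@@H]1C[C@](C)(O)C(=C)[C@H](O)C1 | intermediate
9 | ester of 8 at the secondary hydroxyl with acid 4 (epimers at the propanoate α-carbon) | C=C(C)[C@@H]1C[C@](C)(O)C(=C)[C@H](OC(=O)C(C)C2=CC(=O)OC(C)(C)O2)C1 | intermediate
10 | acylketene from 9 after loss of acetone | C=C(C)[C@@H]1C[C@](C)(O)C(=C)[C@H](OC(=O)C(C)C(=O)C=C=O)C1 | intermediate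
11 | ten-membered dilactone, 2-methyl-3-oxoglutarate bridging O5 and O9 of 8 | C=C(C)[C@@H]1C[C@]2(C)OC(=O)CC(=O)C(C)C(=O)O[C@H](C1)C2=C | intermediate
12 | eight-membered β-keto lactone carrying CO2H at C2 (after the first [3,3] shift) | C=C(C)[C@@H]1CC(C)=C2CC(C(=O)O)C(=O)C(C)C(=O)O[C@@H]2C1 | intermediate
13 | eight-membered β-keto lactone (C1–C2 formed, C10=C5 alkene, O9 ester) | C=C(C)[C@@H]1CC(C)=C2CCC(=O)C(C)C(=O)O[C@@H]2C1 | intermediate
14 | 3-oxoeremophila-9,11-diene-4-carboxylic acid (after the second [3,3] shift; C4 unassigned) | C=C(C)[C@@H]1C[C@]2(C)C(C)(C(=O)O)C(=O)CCC2=CC1 | intermediate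
15 | eremophila-9,11-dien-3-one (4β-CH3, 5β-CH3, 7α-isopropenyl) | C=C(C)[C@@H]1C[C@]2(C)[C@@H](C)C(=O)CCC2=CC1 | intermediate
16 | eremophila-9,11-diene-3,8-dione | C=C(C)[C@@H]1C[C@]2(C)[C@@H](C)C(=O)CCC2=CC1=O | intermediate
17 | dilithium 3α-alkoxide 8-enolate (10α-H, trans-fused) | C=C(C)[C@@H]1C[C@]2(C)[C@@H](C)[C@H]([O-])CC[C@H]2C=C1[O-].[Li+].[Li+] | intermediate
18 | 3α,8-bis(trimethylsilyloxy)eremophila-8,11-diene (10α-H) | C=C(C)[C@@H]1C[C@]2(C)[C@@H](C)[C@H](O[Si](C)(C)C)CC[C@H]2C=C1O[Si](C)(C)C | intermediate
19 | 8α,9α-epoxy-3α,8β-bis(trimethylsilyloxy)eremophil-11-ene | C=C(C)[C@@H]1C[C@]2(C)[C@@H](C)[C@H](O[Si](C)(C)C)CC[C@H]2[C@@H]3O[C@]13O[Si](C)(C)C | intermediate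
20 | 3α,9α-bis(trimethylsilyloxy)eremophil-11-en-8-one | C=C(C)[C@@H]1C[C@]2(C)[C@@H](C)[C@H](O[Si](C)(C)C)CC[C@H]2[C@H](O[Si](C)(C)C)C1=O | intermediate
21 | 3α,9α-dihydroxyeremophil-11-en-8-one (10α-H) | C=C(C)[C@@H]1C[C@]2(C)[C@@H](C)[C@H](O)CC[C@H]2[C@H](O)C1=O | intermediate
22 | eremophil-11-ene-3α,8α,9α-triol (10α-H) | C=C(C)[C@@H]1C[C@]2(C)[C@@H](C)[C@H](O)CC[C@H]2[C@H](O)[C@@H]1O | intermediate
23 | 8,9-O-isopropylidene derivative of 22 | C=C(C)[C@@H]1C[C@]2(C)[C@@H](C)[C@H](O)CC[C@H]2[C@@H]3OC(C)(C)O[C@H]13 | intermediate
24 | (S)-pent-1-yn-3-ol | CC[C@H](O)C#C | starting material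
25 | (S)-4-hydroxyhex-2-ynoic acid | CC[C@H](O)C#CC(=O)O | intermediate
26 | hex-2-ynoic acid | CCCC#CC(=O)O | starting material
27 | hex-2-ynoyl chloride | CCCC#CC(=O)Cl | intermediate
28 | (S)-4-(hex-2-ynoyloxy)hex-2-ynoic acid | CC[C@H](OC(=O)C#CCCC)C#CC(=O)O | intermediate
29 | 3α-O-[(S)-4-(hex-2-ynoyloxy)hex-2-ynoyl] derivative of 23 | C=C(C)[C@@H]1C[C@]2(C)[C@@H](C)[C@H](OC(=O)C#C[C@H](CC)OC(=O)C#CCCC)CC[C@H]2[C@@H]3OC(C)(C)O[C@H]13 | intermediate
30 | 3α-O-[(S,Z)-4-((Z)-hex-2-enoyloxy)hex-2-enoyl] derivative of 23 | C=C(C)[C@@H]1C[C@]2(C)[C@@H](C)[C@H](OC(=O)/C=C\[C@H](CC)OC(=O)/C=C\CCC)CC[C@H]2[C@@H]3OC(C)(C)O[C@H]13 | intermediate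
31 | CNP0271544.1 | C=C(C)[C@@H]1C[C@]2(C)[C@@H](C)[C@H](OC(=O)/C=C\[C@H](CC)OC(=O)/C=C\CCC)CC[C@H]2[C@H](O)[C@@H]1O | target

**Step count and risks**

Total step count: 18. Longest linear sequence: 13 steps (steps 4 to 13 and 16 to 18 from (S)-carvone; the branch through steps 1 to 3 is equally long).

Step 8 (key step). The two sigmatropic shifts may occur in the reverse order (secondary ester first), the ketene may be captured between molecules, or the tertiary allylic ester may eliminate before it rearranges. The fallback sets out from 8 and returns at 15 with known reactions only. The secondary hydroxyl of 8 is acylated with propionic anhydride (Et3N, DMAP) to propionate F1. A Johnson–Claisen rearrangement of the tertiary allylic alcohol with triethyl orthoacetate (propionic acid cat., 140 °C) forms C1–C2 and moves the alkene to C10=C5, giving diester F2. An Ireland–Claisen rearrangement of the allylic propionate (LDA, TMSCl, Et3N, THF, −78 °C to rt) forms C4–C5 with the same transfer from the C9–O bond and gives acid F3, which TMSCHN2 converts to methyl ester F4. Dieckmann condensation (KOt-Bu, THF) closes ring A to β-keto ester F5, and Krapcho decarboxylation (LiCl, wet DMSO, 150 °C) gives 15.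

Step 9. Hydrogen abstraction may also occur at C1 or at the allylic positions of the isopropenyl group, and the isopropenyl ketone formed may slip into conjugation. The fallback sets out from 15 and returns at 16. Sensitized photooxygenation (O2, tetraphenylporphyrin, light, CH2Cl2, 0 °C; Schenck ene reaction, much faster on the trisubstituted ring alkene than on isopropenyl) should give the tertiary 10α-hydroperoxide F6. Its allylic hydroperoxide rearrangement on standing in CHCl3 gives the secondary 8α-hydroperoxide F7, and dehydration with Ac2O and pyridine (Kornblum–DeLaMare type) gives 16.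

Step 10. The enolate may be over-reduced through proton exchange, the C3 ketone may be reduced incompletely, and the regiodefined enol ether may be lost on work-up. The fallback sets out from 16 and returns at 18. The reduction (Li, NH3, t-BuOH) is quenched with NH4Cl to give the saturated trans-fused hydroxy ketone F8. A separate kinetic deprotonation at the C9 methylene (LDA, 3 equiv, THF, −78 °C) in the presence of TMSCl then gives the same bis-silyl compound 18.

**Further compounds**

F1 | step 8 | propionate of 8 at the secondary hydroxyl | C=C(C)[C@@H]1C[C@](C)(O)C(=C)[C@H](OC(=O)CC)C1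
F2 | step 8 | ethyl 3-[(4R,6R)-2-methyl-4-isopropenyl-6-(propanoyloxy)cyclohex-1-enyl]propanoate | C=C(C)[C@@H]1CC(C)=C(CCC(=O)OCC)[C@H](OC(=O)CC)C1
F3 | step 8 | 2-[2-(3-ethoxy-3-oxopropyl)-1-methyl-5-isopropenylcyclohex-2-enyl]propanoic acid (C5 as in 15; α-carbon unassigned) | C=C(C)[C@@H]1C[C@](C)(C(C)C(=O)O)C(CCC(=O)OCC)=CC1
F4 | step 8 | methyl ester of F3 | C=C(C)[C@@H]1C[C@](C)(C(C)C(=O)OC)C(CCC(=O)OCC)=CC1
F5 | step 8 | ethyl 3-oxoeremophila-9,11-diene-2-carboxylate (C2 and C4 unassigned) | C=C(C)[C@@H]1C[C@]2(C)C(C)C(=O)C(C(=O)OCC)CC2=CC1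
F6 | step 9 | 10α-hydroperoxyeremophila-8,11-dien-3-one | C=C(C)[C@@H]1C[C@]2(C)[C@@H](C)C(=O)CC[C@@]2(OO)C=C1
F7 | step 9 | 8α-hydroperoxyeremophila-9,11-dien-3-one | C=C(C)[C@@H]1C[C@]2(C)[C@@H](C)C(=O)CCC2=C[C@@H]1OO
F8 | step 10 | 3α-hydroxyeremophil-11-en-8-one (10α-H) | C=C(C)[C@@H]1C[C@]2(C)[C@@H](C)[C@H](O)CC[C@H]2CC1=O
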